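Rings B and A are cut through the ring, not at their crowded aryl–oxygen bonds. Each is a phloroglucinol whose C2 carries the oxygen of the preceding ring, flanked by oxygenated C1 and C3 with the C5 oxygen para. In ring B the C1 oxygen anchors ring A. One aryloxyketene and two ethoxyacetylenes map onto this 2-aryloxy-3,5-diethoxyphenol. The key step heats ethoxyacetylene with a 4-aryloxy-3-ethoxycyclobutenone hung on the para oxygen of ring C of a C–D diaryl ether. Ring B is completed in one operation and only its C1 hydroxyl is free. That hydroxyl restarts the cycle for ring A, and BBr3 then frees all ten hydroxyls.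

Key step: step 5

Conventions:
- Ring D is the terminal 3,4,5-trioxygenated ring, ring C is bonded to D, ring B is bonded to C, and ring A is the terminal 2,4,6-trihydroxyphenoxy ring.
- Rings B and A are numbered as phenols. C1 bears the OH released by the benzannulation and C2 bears the oxygen of the preceding ring.
- ArCD = 3,5-dimethoxy-4-(3,4,5-trimethoxyphenoxy)phenyl.
- ArBCD = 3,5-diethoxy-2-(ArCD-oxy)phenyl.
- No stereocentre is present in the target. Every cyclobutenone and cyclohexadienone on the route is racemic.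

Assumption: ethoxyacetylene is used as its commercial solution in hexanes, and the hydrocarbon is an inert co-solvent in every step.

Step 1
Reactants: 1 5-bromo-1,2,3-trimethoxybenzene (ring D); 2 2,6-dimethoxyphenol (ring C)
Product: 3 5-(2,6-dimethoxyphenoxy)-1,2,3-trimethoxybenzene (C–D diaryl ether)
Conditions: CuI (10 mol %), picolinic acid (20 mol %), K3PO4, DMSO, 90 °C, argon
Reagents that add atoms: none
Why: Ligand-accelerated Ullmann ether coupling accepts a 2,6-disubstituted phenoxide when the brominated carbon has hydrogen on both sides, as C5 of 1 has, so all crowding lies on the nucleophile.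

Step 2
Reactants: 3 C–D diaryl ether
Product: 5 3,5-dimethoxy-4-(3,4,5-trimethoxyphenoxy)phenol (ArCD–OH), via C–D boronate 4 (not isolated)
Conditions: [Ir(OMe)(cod)]2 (1.5 mol %), 4,4'-di-tert-butyl-2,2'-bipyridine (3 mol %), B2pin2, THF, 80 °C; then 30% aq H2O2, aq NaOH, 0 °C
Reagents that add atoms: bis(pinacolato)diboron CC1(C)OB(OC1(C)C)B1OC(C)(C)C(C)(C)O1 (boryl group of 4 only); hydrogen peroxide OO (phenol oxygen of 5)
Why: Sterically governed iridium-catalysed C–H borylation should reach only C4–H of ring C, the one C–H whose two neighbours both carry hydrogen, and peroxide oxidation of the boronate (aryl shift from boron to oxygen) puts the OH on that same carbon.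

Step 3
Reactants: 5 ArCD–OH; 6 ethyl bromoacetate
Product: 8 2-(ArCD-oxy)acetic acid, via ethyl ester 7 (not isolated)
Conditions: K2CO3, MeCN, 60 °C; then LiOH, THF–H2O, rt; 1 M HCl, 0 °C
Reagents that add atoms: lithium hydroxide [Li+].[OH-] (hydroxyl oxygen of the acid)
Why: Williamson alkylation of an unhindered phenoxide by a primary α-bromo ester, followed by saponification in the same flask, is routine, and nothing else in 5 is nucleophilic or base-labile.

Step 4
Reactants: 8 2-(ArCD-oxy)acetic acid; 9 ethoxyacetylene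
Product: 12 (±)-4-(ArCD-oxy)-3-ethoxycyclobut-2-en-1-one, via acid chloride 10 (not isolated), via aryloxyketene 11 (not isolated)
Conditions: Me2C=C(Cl)NMe2 (1.0 equiv), CH2Cl2, 0 °C; then this solution added over 4 h to 9 (4 equiv), Et3N (1.5 equiv), CH2Cl2, 0 °C to rt; chromatography on Et3N-deactivated silica
Reagents that add atoms: 1-chloro-N,N,2-trimethylprop-1-en-1-amine CC(C)=C(Cl)N(C)C (chlorine of 10 only; nothing of it remains in 12)
Why: The α-chloroenamine makes 10 without HCl or a Lewis acid, so the activated ring C carbons ortho to OCH2 are not acylated; Et3N then eliminates HCl to ketene 11, kept dilute by slow addition, and the known ketene–ynol ether [2+2] cycloaddition joins the alkyne CH to the ketene carbonyl carbon and C(OEt) to the aryloxy carbon, forming C4 as a racemic stereocentre.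

Step 5
Reactants: 12 (±)-4-(ArCD-oxy)-3-ethoxycyclobut-2-en-1-one; 9 ethoxyacetylene
Product: 17 2-(ArCD-oxy)-3,5-diethoxyphenol (B–C–D phenol), via vinylketene 13 (not isolated), via vinylcyclobutenone 14 (not isolated), via dienylketene 15 (not isolated), via cyclohexadienone 16 (not isolated)
Conditions: 9 (6 equiv in three portions), toluene, sealed tube, 100 °C, argon; then K2CO3, MeOH, rt, argon
Reagents that add atoms: none
Why: Proposed new method: heating breaks C1–C4 of 12 in a conrotatory four-electron electrocyclic opening, the C4 aryloxy donor turning outward, and gives vinylketene 13, whose C1=C2 bond takes up 9 in a [2+2] cycloaddition (alkyne CH to C1, alkyne C(OEt) to C2) that closes the four-membered ring of 14. Reversible reopening of 14 gives dienylketene 15, and the isomer with the enol ether arm cis to the ketene is drained by disrotatory six-electron electrocyclization (C1–C4 bond), the closure that forms ring B as dienone 16 before tautomerization to phenol 17. The closest known reaction types are the Danheiser benzannulation of cyclobutenones with alkoxyalkynes and the thermal combination of a ketene with two ethoxyalkynes to phloroglucinol diethers; what has not been shown is a cyclobutenone bearing an aryloxy group at C4 next to a C3 ethoxy group, although outward rotation of a C4 oxygen donor is established in the ring expansions of 4-hydroxy- and 4-alkoxycyclobutenones. No stereocentre survives, since C4 of 12 and 14 and C6 of 16 are racemic and end as sp2 carbons of the arene. The step needs regioselectivity and periselectivity: the polarized ynol ether delivers its CH to the electrophilic ketene carbon each time, so both OEt groups end meta to the new OH and the aryloxy carbon lies between OH and OEt, while ketenes add alkynes across C=C in preference to a [4+2] mode that would place the aryloxy group para to OH. At 100 °C the retro-ene loss of ethylene from 9 should stay slower than its capture, 9 is replenished in portions, and any phenol ester formed by ketene capture is returned to 17 by the closing methanolysis.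

Step 6
Reactants: 17 B–C–D phenol; 6 ethyl bromoacetate
Product: 19 2-(ArBCD-oxy)acetic acid, via ethyl ester 18 (not isolated)
Conditions: K2CO3, MeCN, 60 °C; then LiOH, THF–H2O, rt; 1 M HCl, 0 °C
Reagents that add atoms: lithium hydroxide [Li+].[OH-] (hydroxyl oxygen of the acid)
Why: Williamson alkylation of the only free hydroxyl, C1–OH of ring B, which has hydrogen on one ortho side, followed by saponification, makes the future A–O–B junction as a plain O–CH2 bond instead of a doubly hindered aryl coupling.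

Step 7
Reactants: 19 2-(ArBCD-oxy)acetic acid; 9 ethoxyacetylene
Product: 22 (±)-4-(ArBCD-oxy)-3-ethoxycyclobut-2-en-1-one, via acid chloride 20 (not isolated), via aryloxyketene 21 (not isolated)
Conditions: Me2C=C(Cl)NMe2 (1.0 equiv), CH2Cl2, 0 °C; then this solution added over 4 h to 9 (4 equiv), Et3N (1.5 equiv), CH2Cl2, 0 °C to rt; chromatography on Et3N-deactivated silica
Reagents that add atoms: 1-chloro-N,N,2-trimethylprop-1-en-1-amine CC(C)=C(Cl)N(C)C (chlorine of 20 only; nothing of it remains in 22)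
Why: As in step 4, neutral acid chloride formation spares the strongly activated C6–H of ring B from ring closure to a benzofuranone, and the ketene–ynol ether [2+2] cycloaddition, polarity-controlled in the same sense, sets C4 as a racemic stereocentre.

Step 8
Reactants: 22 (±)-4-(ArBCD-oxy)-3-ethoxycyclobut-2-en-1-one; 9 ethoxyacetylene
Product: 27 2-(ArBCD-oxy)-3,5-diethoxyphenol (A–B–C–D tetramer, five OMe, four OEt, one OH), via vinylketene 23 (not isolated), via vinylcyclobutenone 24 (not isolated), via dienylketene 25 (not isolated), via cyclohexadienone 26 (not isolated)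
Conditions: 9 (6 equiv in three portions), toluene, sealed tube, 100 °C, argon; then K2CO3, MeOH, rt, argon
Reagents that add atoms: none
Why: Proposed new method: the cascade of step 5 (conrotatory opening of 22 with the C4 aryloxy group turning outward to 23, polarity-controlled [2+2] addition of 9 to 24, reopening to 25, six-electron electrocyclization to 26, tautomerization) should build ring A on the C1 oxygen of ring B, the closest known reaction type again being the Danheiser benzannulation of cyclobutenones with alkoxyalkynes, not yet shown for 4-aryloxy-3-ethoxycyclobutenones, and the larger aryloxy group sits on the outward terminus, away from the ketene carbon until the last ring closure.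

Step 9
Reactants: 27 A–B–C–D tetramer
Product: 28 2-{2-[3,5-dihydroxy-4-(3,4,5-trihydroxyphenoxy)phenoxy]-3,5-dihydroxyphenoxy}benzene-1,3,5-triol (CNP0018314.0)
Conditions: BBr3 (20 equiv), CH2Cl2, −78 °C to rt, argon; degassed H2O, 0 °C; EtOAc extraction in the presence of ascorbic acid; Sephadex LH-20, degassed MeOH
Reagents that add atoms: none
Why: In this Lewis-acid ether cleavage BBr3 binds each alkyl aryl ether oxygen and bromide removes methyl or ethyl by SN2 attack at the alkyl carbon, a path closed to the three diaryl ether oxygens, whose carbons are all sp2, so only the nine alkyl groups should be lost.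

Compound list
1 | 5-bromo-1,2,3-trimethoxybenzene | COc1cc(Br)cc(OC)c1OC | starting material
2 | 2,6-dimethoxyphenol | COc1cccc(OC)c1O | starting material
3 | 5-(2,6-dimethoxyphenoxy)-1,2,3-trimethoxybenzene | COc1cccc(OC)c1Oc1cc(OC)c(OC)c(OC)c1 | intermediate
4 | 2-(ArCD)-4,4,5,5-tetramethyl-1,3,2-dioxaborolane | COc1cc(B2OC(C)(C)C(C)(C)O2)cc(OC)c1Oc1cc(OC)c(OC)c(OC)c1 | intermediate
5 | 3,5-dimethoxy-4-(3,4,5-trimethoxyphenoxy)phenol | COc1cc(O)cc(OC)c1Oc1cc(OC)c(OC)c(OC)c1 | intermediate
6 | ethyl bromoacetate | CCOC(=O)CBr | starting material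
7 | ethyl 2-(ArCD-oxy)acetate | CCOC(=O)COc1cc(OC)c(Oc2cc(OC)c(OC)c(OC)c2)c(OC)c1 | intermediate
8 | 2-(ArCD-oxy)acetic acid | OC(=O)COc1cc(OC)c(Oc2cc(OC)c(OC)c(OC)c2)c(OC)c1 | intermediate
9 | ethoxyacetylene | CCOC#C | starting material
10 | 2-(ArCD-oxy)acetyl chloride | O=C(Cl)COc1cc(OC)c(Oc2cc(OC)c(OC)c(OC)c2)c(OC)c1 | intermediate
11 | (ArCD-oxy)ketene | O=C=COc1cc(OC)c(Oc2cc(OC)c(OC)c(OC)c2)c(OC)c1 | intermediate
12 | (±)-4-(ArCD-oxy)-3-ethoxycyclobut-2-en-1-one | CCOC1=CC(=O)C1Oc1cc(OC)c(Oc2cc(OC)c(OC)c(OC)c2)c(OC)c1 | intermediate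
13 | (3Z)-4-(ArCD-oxy)-3-ethoxybuta-1,3-dien-1-one | O=C=C/C(OCC)=C/Oc1cc(OC)c(Oc2cc(OC)c(OC)c(OC)c2)c(OC)c1 | intermediate
14 | (±)-4-[(Z)-2-(ArCD-oxy)-1-ethoxyethenyl]-3-ethoxycyclobut-2-en-1-one | CCOC1=CC(=O)C1/C(OCC)=C/Oc1cc(OC)c(Oc2cc(OC)c(OC)c(OC)c2)c(OC)c1 | intermediate
15 | (3E,5Z)-6-(ArCD-oxy)-3,5-diethoxyhexa-1,3,5-trien-1-one | O=C=C/C(OCC)=C\C(OCC)=C\Oc1cc(OC)c(Oc2cc(OC)c(OC)c(OC)c2)c(OC)c1 | intermediate
16 | (±)-6-(ArCD-oxy)-3,5-diethoxycyclohexa-2,4-dien-1-one | CCOC1=CC(=O)C(Oc2cc(OC)c(Oc3cc(OC)c(OC)c(OC)c3)c(OC)c2)C(OCC)=C1 | intermediate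
17 | 2-(ArCD-oxy)-3,5-diethoxyphenol | CCOc1cc(O)c(Oc2cc(OC)c(Oc3cc(OC)c(OC)c(OC)c3)c(OC)c2)c(OCC)c1 | intermediate
18 | ethyl 2-(ArBCD-oxy)acetate | CCOC(=O)COc1cc(OCC)cc(OCC)c1Oc1cc(OC)c(Oc2cc(OC)c(OC)c(OC)c2)c(OC)c1 | intermediate
19 | 2-(ArBCD-oxy)acetic acid | OC(=O)COc1cc(OCC)cc(OCC)c1Oc1cc(OC)c(Oc2cc(OC)c(OC)c(OC)c2)c(OC)c1 | intermediate
20 | 2-(ArBCD-oxy)acetyl chloride | CCOc1cc(OCC(=O)Cl)c(Oc2cc(OC)c(Oc3cc(OC)c(OC)c(OC)c3)c(OC)c2)c(OCC)c1 | intermediate
21 | (ArBCD-oxy)ketene | O=C=COc1cc(OCC)cc(OCC)c1Oc1cc(OC)c(Oc2cc(OC)c(OC)c(OC)c2)c(OC)c1 | intermediate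
22 | (±)-4-(ArBCD-oxy)-3-ethoxycyclobut-2-en-1-one | CCOC1=CC(=O)C1Oc1cc(OCC)cc(OCC)c1Oc1cc(OC)c(Oc2cc(OC)c(OC)c(OC)c2)c(OC)c1 | intermediate
23 | (3Z)-4-(ArBCD-oxy)-3-ethoxybuta-1,3-dien-1-one | O=C=C/C(OCC)=C/Oc1cc(OCC)cc(OCC)c1Oc1cc(OC)c(Oc2cc(OC)c(OC)c(OC)c2)c(OC)c1 | intermediate
24 | (±)-4-[(Z)-2-(ArBCD-oxy)-1-ethoxyethenyl]-3-ethoxycyclobut-2-en-1-one | CCOC1=CC(=O)C1/C(OCC)=C/Oc1cc(OCC)cc(OCC)c1Oc1cc(OC)c(Oc2cc(OC)c(OC)c(OC)c2)c(OC)c1 | intermediate
25 | (3E,5Z)-6-(ArBCD-oxy)-3,5-diethoxyhexa-1,3,5-trien-1-one | O=C=C/C(OCC)=C\C(OCC)=C\Oc1cc(OCC)cc(OCC)c1Oc1cc(OC)c(Oc2cc(OC)c(OC)c(OC)c2)c(OC)c1 | intermediate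
26 | (±)-6-(ArBCD-oxy)-3,5-diethoxycyclohexa-2,4-dien-1-one | CCOC1=CC(=O)C(Oc2cc(OCC)cc(OCC)c2Oc2cc(OC)c(Oc3cc(OC)c(OC)c(OC)c3)c(OC)c2)C(OCC)=C1 | intermediate
27 | 2-(ArBCD-oxy)-3,5-diethoxyphenol | CCOc1cc(O)c(Oc2cc(OCC)cc(OCC)c2Oc2cc(OC)c(Oc3cc(OC)c(OC)c(OC)c3)c(OC)c2)c(OCC)c1 | intermediate
28 | 2-{2-[3,5-dihydroxy-4-(3,4,5-trihydroxyphenoxy)phenoxy]-3,5-dihydroxyphenoxy}benzene-1,3,5-triol | Oc1cc(O)c(Oc2cc(O)cc(O)c2Oc2cc(O)c(Oc3cc(O)c(O)c(O)c3)c(O)c2)c(O)c1 | target

Total step count: 9
Longest linear sequence: 9 steps (from 1 or 2 to 28)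

Steps most likely to fail

1. Step 5 (ring B benzannulation).
   - What may go wrong: the C3 ethoxy group stabilises the cyclobutenone. Ring opening may therefore need a temperature at which ethoxyacetylene loses ethylene faster than it is captured. The vinylketene may also dimerise or add the alkyne in the [4+2] sense.
   - Fallback: it uses known chemistry, also bypasses steps 3 and 4, sets out from boronate 4 (isolated this time) and comes back at 17. Ring B is brought in as a finished hindered phenol and joined to the unhindered para carbon of ring C, the same pairing as in step 1. Boronate 4 is converted with CuBr2 in aqueous methanol into 5-(4-bromo-2,6-dimethoxyphenoxy)-1,2,3-trimethoxybenzene F1. Separately, bought 2,4,6-trihydroxybenzaldehyde is ethylated twice (EtI, K2CO3, the formyl-chelated hydroxyl staying free) to 4,6-diethoxy-2-hydroxybenzaldehyde F2. This is benzylated (BnBr, K2CO3) to 2-benzyloxy-4,6-diethoxybenzaldehyde F3, oxidised by Baeyer–Villiger reaction (mCPBA) to 2-benzyloxy-4,6-diethoxyphenyl formate F4, and methanolysed (K2CO3, MeOH) to 2-benzyloxy-4,6-diethoxyphenol F5. Ullmann coupling of F5 with F1 (CuI, picolinic acid, K3PO4, DMSO, argon) should give 1-benzyloxy-3,5-diethoxy-2-(ArCD-oxy)benzene F6. Hydrogenolysis (H2, Pd/C) then returns 17.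

2. Step 8 (ring A benzannulation).
   - What may go wrong: the same narrow thermal window applies, made worse by crowding around C4 of 22. That crowding slows the last ring closure and leaves the ketenes time to oligomerise.
   - Fallback: it uses known chemistry, also bypasses steps 6 and 7, sets out from 17 and comes back at 28. Phenol 17 is joined by Ullmann coupling (CuI, N,N-dimethylglycine, Cs2CO3, dioxane, 100 °C, argon) to bought 4-bromo-3,5-dimethoxybenzaldehyde, whose C–Br bond is activated by the para formyl group. This gives 4-(ArBCD-oxy)-3,5-dimethoxybenzaldehyde F7. Baeyer–Villiger oxidation (mCPBA, CH2Cl2) turns the formyl carbon into the missing C5 oxygen of ring A as 4-(ArBCD-oxy)-3,5-dimethoxyphenyl formate F8. Methanolysis (K2CO3, MeOH) gives 4-(ArBCD-oxy)-3,5-dimethoxyphenol F9. BBr3 under the conditions of step 9 removes its seven methyl and two ethyl groups to give 28.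

3. Step 9 (global dealkylation).
   - What may go wrong: partly cleaved boron aryloxides may precipitate from CH2Cl2 before all nine alkyl groups are gone. The free decaphenol, ring D above all, may autoxidise during aqueous isolation and chromatography.
   - Fallback: it sets out from 27 and comes back at 28, and the polyphenol is purified as a protected derivative instead of in free form. After BBr3 treatment and quench, the crude material is peracetylated (Ac2O, pyridine) to the deca-acetate of 28 F10. This is an air-stable compound that can be chromatographed on silica and freed from under-cleaved ethers. Hydrazinolysis (N2H4·H2O, degassed MeCN, 0 °C to rt, argon) then releases 28 under reducing, near-neutral conditions, so that only a filtration through Sephadex LH-20 remains.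

Further compounds
F1 | step 5 | 5-(4-bromo-2,6-dimethoxyphenoxy)-1,2,3-trimethoxybenzene | COc1cc(Br)cc(OC)c1Oc1cc(OC)c(OC)c(OC)c1
F2 | step 5 | 4,6-diethoxy-2-hydroxybenzaldehyde | CCOc1cc(O)c(C=O)c(OCC)c1
F3 | step 5 | 2-benzyloxy-4,6-diethoxybenzaldehyde | CCOc1cc(OCc2ccccc2)c(C=O)c(OCC)c1
F4 | step 5 | 2-benzyloxy-4,6-diethoxyphenyl formate | CCOc1cc(OCc2ccccc2)c(OC=O)c(OCC)c1
F5 | step 5 | 2-benzyloxy-4,6-diethoxyphenol | CCOc1cc(OCc2ccccc2)c(O)c(OCC)c1
F6 | step 5 | 1-benzyloxy-3,5-diethoxy-2-(ArCD-oxy)benzene | CCOc1cc(OCc2ccccc2)c(Oc2cc(OC)c(Oc3cc(OC)c(OC)c(OC)c3)c(OC)c2)c(OCC)c1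
F7 | step 8 | 4-(ArBCD-oxy)-3,5-dimethoxybenzaldehyde | COc1cc(C=O)cc(OC)c1Oc1cc(OCC)cc(OCC)c1Oc1cc(OC)c(Oc2cc(OC)c(OC)c(OC)c2)c(OC)c1
F8 | step 8 | 4-(ArBCD-oxy)-3,5-dimethoxyphenyl formate | COc1cc(OC=O)cc(OC)c1Oc1cc(OCC)cc(OCC)c1Oc1cc(OC)c(Oc2cc(OC)c(OC)c(OC)c2)c(OC)c1
F9 | step 8 | 4-(ArBCD-oxy)-3,5-dimethoxyphenol | COc1cc(O)cc(OC)c1Oc1cc(OCC)cc(OCC)c1Oc1cc(OC)c(Oc2cc(OC)c(OC)c(OC)c2)c(OC)c1
F10 | step 9 | deca-acetate of 28 | CC(=O)Oc1cc(OC(C)=O)c(Oc2cc(OC(C)=O)cc(OC(C)=O)c2Oc2cc(OC(C)=O)c(Oc3cc(OC(C)=O)c(OC(C)=O)c(OC(C)=O)c3)c(OC(C)=O)c2)c(OC(C)=O)c1
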